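**Retrosynthetic overview**
1. Target ⇒ its aryl acetate ⇒ C7–C8 bond by photochemical 1,6-hydrogen transfer and radical recombination (Norrish–Yang) of a 5-aryl-4-(arylmethoxymethyl)tetrahydrofuran-3-one made in the same flask from the secondary alcohol; this closes ring B and sets C7 and C8.
2. That alcohol ⇒ C9'–O–C7 ether by reductive etherification (through a cis-fused acetal) of a 2-aryl-3-(hydroxymethyl)tetrahydrofuran-4-ol with vanillin acetate.
3. The diol (ring A) ⇒ C7'–O bond by acid cycloetherification through the benzylic cation of an acyclic tetraol ⇒ lactone reduction of an aldol adduct.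
4. Aldol adduct ⇒ C8'–C7' bond by dianion aldol of (R)-3-hydroxy-γ-butyrolactone with veratraldehyde.
5. Ring order: ring A (veratryl tetrahydrofuran) first, ring B (guaiacyl tetrahydrofuran) last. The purchased carbinol centre controls C8', C8' controls C7', the carbinol is then oxidised away, and C8 and C7 are re-set by the cis ring fusion.

Assumption: lignan numbering is used in the comments (C7–C9 for the guaiacyl C6C3 unit, C7'–C9' for the veratryl unit), and the three starting materials are taken as purchased.

**Step 1**
Reactants: 1 (4R)-4-hydroxyoxolan-2-one; 2 3,4-dimethoxybenzaldehyde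
Product: 3 (3R,4R)-3-[(3,4-dimethoxyphenyl)(hydroxy)methyl]-4-hydroxyoxolan-2-one (both carbinol epimers)
Conditions: LiN(iPr)2 (2.2 equiv), THF, −78 °C; then 2, −78 → −40 °C; AcOH
Reagents that add atoms: none
Why: Fráter–Seebach-type dianion aldol in which the lithium alkoxide blocks its own face, so the lactone enolate attacks the aldehyde anti to the C4 oxygen and sets C3 (the future C8') trans to it, while the carbinol centre may form as a mixture because it is ionised in step 2.

**Step 2**
Reactants: 3 (3R,4R)-3-[(3,4-dimethoxyphenyl)(hydroxy)methyl]-4-hydroxyoxolan-2-one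
Product: 5 (3R,4S,5S)-5-(3,4-dimethoxyphenyl)-4-(hydroxymethyl)oxolan-3-ol, via tetraol 4 (not isolated)
Conditions: LiAlH4, THF, 0 → 65 °C; H2O/NaOH work-up; then TsOH·H2O (10 mol %), MeCN, 23 °C
Reagents that add atoms: none
Why: LiAlH4 reduction of the lactone followed by SN1 cycloetherification, in which acid ionises the dimethoxy-stabilised benzylic alcohol of either epimer and the terminal primary hydroxyl closes the only accessible five-membered ring, the aryl group settling trans to the adjacent CH2OH and so setting C7' (ring A).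

**Step 3**
Reactants: 5 (3R,4S,5S)-5-(3,4-dimethoxyphenyl)-4-(hydroxymethyl)oxolan-3-ol; 6 4-formyl-2-methoxyphenyl acetate
Product: 8 4-({[(2S,3S,4R)-2-(3,4-dimethoxyphenyl)-4-hydroxyoxolan-3-yl]methoxy}methyl)-2-methoxyphenyl acetate, via cyclic acetal 7 (not isolated)
Conditions: Cu(OTf)2 (10 mol %), 4 Å MS, MeCN, 23 °C; then Et3SiH (3 equiv), 0 → 23 °C
Reagents that add atoms: none
Why: One-pot Lewis-acid acetalisation and regioselective reductive acetal opening (reductive etherification), in which the cis-1,3-diol forms the cis-fused six-membered arylidene acetal 7 with the aryl group equatorial and silane reduction under Cu(OTf)2, as with 4,6-O-benzylidene hexopyranosides, leaves the arylmethyl group on the primary oxygen; the acetal centre is destroyed, so no stereocentre is set.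

**Step 4**
Reactants: 8 4-({[(2S,3S,4R)-2-(3,4-dimethoxyphenyl)-4-hydroxyoxolan-3-yl]methoxy}methyl)-2-methoxyphenyl acetate
Product: 11 (1S,2R,5R,6S)-6-(3,4-dimethoxyphenyl)-2-(4-hydroxy-3-methoxyphenyl)-3,7-dioxabicyclo[3.3.0]octan-1-ol, via keto ether 9 (not isolated), via furofuranol acetate 10 (not isolated)
Conditions: [Ir(C5Me5)Cl2]2 (1 mol %), K2CO3 (5 mol %), acetone (0.1 M), 40 °C, dark; dilute with acetone to 5 mM, Ar, hν (310 nm), 15 °C; then MeOH, K2CO3, 0 °C
Reagents that add atoms: none
Why: Proposed new method: a one-flask dehydrogenative Norrish–Yang cyclisation in which acetone is at once hydrogen acceptor, solvent, light filter for the two aryl groups and triplet sensitiser — [Ir(C5Me5)Cl2]2/K2CO3 first effects Oppenauer-type transfer dehydrogenation of the only free (secondary) alcohol to keto ether 9, triplet acetone then passes its energy to 9, whose carbonyl oxygen abstracts the benzylic ether hydrogen at C7 through a seven-membered transition state (1,6-hydrogen transfer), and the 1,5-biradical collapses to the C7–C8 bond, the cis ring fusion being the only geometrically possible one (C8 set by C8') and the aryl group closing on the convex face cis to the new hydroxyl (C7), after which methanolysis frees the phenol; the closest known reactions are iridium-catalysed Oppenauer oxidation in acetone and the direct-irradiation δ-hydrogen-abstraction photocyclisation of isolated β-(arylmethoxy) ketones to 3-hydroxytetrahydrofurans, as used for paulownin-type 1-hydroxyfurofurans.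

**Compound list**
1 | (4R)-4-hydroxyoxolan-2-one [(R)-3-hydroxy-γ-butyrolactone] | O=C1C[C@@H](O)CO1 | starting material
2 | 3,4-dimethoxybenzaldehyde (veratraldehyde) | COc1ccc(C=O)cc1OC | starting material
3 | (3R,4R)-3-[(3,4-dimethoxyphenyl)(hydroxy)methyl]-4-hydroxyoxolan-2-one (ring substituents trans; carbinol epimers) | O=C1OC[C@H](O)[C@H]1C(O)c1ccc(OC)c(OC)c1 | intermediate
4 | (2R,3R)-2-[(3,4-dimethoxyphenyl)(hydroxy)methyl]butane-1,3,4-triol (carbinol epimers) | OC[C@H](O)[C@H](CO)C(O)c1ccc(OC)c(OC)c1 | intermediate
5 | (3R,4S,5S)-5-(3,4-dimethoxyphenyl)-4-(hydroxymethyl)oxolan-3-ol (aryl trans to CH2OH; CH2OH cis to OH) | OC[C@H]1[C@@H](O)CO[C@@H]1c1ccc(OC)c(OC)c1 | intermediate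
6 | 4-formyl-2-methoxyphenyl acetate (vanillin acetate) | CC(=O)Oc1ccc(C=O)cc1OC | starting material
7 | 4-[(2R,4aR,5S,7aR)-5-(3,4-dimethoxyphenyl)tetrahydro-4H-furo[3,4-d][1,3]dioxin-2-yl]-2-methoxyphenyl acetate (cis-fused acetal; aryl equatorial) | COc1cc(ccc1OC(C)=O)[C@@H]1OC[C@H]2[C@@H](O1)CO[C@@H]2c1ccc(OC)c(OC)c1 | intermediate
8 | 4-({[(2S,3S,4R)-2-(3,4-dimethoxyphenyl)-4-hydroxyoxolan-3-yl]methoxy}methyl)-2-methoxyphenyl acetate | CC(=O)Oc1ccc(COC[C@H]2[C@@H](O)CO[C@@H]2c2ccc(OC)c(OC)c2)cc1OC | intermediate
9 | 4-({[(2S,3R)-2-(3,4-dimethoxyphenyl)-4-oxooxolan-3-yl]methoxy}methyl)-2-methoxyphenyl acetate | CC(=O)Oc1ccc(COC[C@H]2C(=O)CO[C@@H]2c2ccc(OC)c(OC)c2)cc1OC | intermediate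
10 | 4-[(1S,2R,5R,6S)-6-(3,4-dimethoxyphenyl)-1-hydroxy-3,7-dioxabicyclo[3.3.0]octan-2-yl]-2-methoxyphenyl acetate | COc1cc([C@H]2OC[C@@H]3[C@@H](c4ccc(OC)c(OC)c4)OC[C@]23O)ccc1OC(C)=O | intermediate
11 | (1S,2R,5R,6S)-6-(3,4-dimethoxyphenyl)-2-(4-hydroxy-3-methoxyphenyl)-3,7-dioxabicyclo[3.3.0]octan-1-ol (CNP0141816.1) | COc1cc([C@H]2OC[C@@H]3[C@@H](c4ccc(OC)c(OC)c4)OC[C@]23O)ccc1O | target

**Step count and risks**
Total step count: 4. Longest linear sequence: 4 steps (from 1).

The three steps most likely to fail:

Step 4 (the proposed new method) is the least certain. The β-alkoxy ketone 9 may lose the arylmethanol by retro-oxa-Michael reaction under K2CO3. Triplet acetone may abstract hydrogen from the benzylic ether positions of 9 or 10. Acetone as a hydrogen-bond acceptor may lower the exo:endo ratio at C7 compared with a hydrocarbon solvent (the minor C7 epimer is removed by chromatography in any case). α-Cleavage of the α-alkoxy ketone can also compete. The fallback is the known stepwise sequence, setting out from 8. Dess–Martin periodinane (CH2Cl2, NaHCO3, 23 °C) gives ketone 9, which is isolated. Irradiation of 9 (5 mM, degassed benzene, Pyrex-filtered medium-pressure mercury lamp) is the classical direct-excitation Norrish–Yang cyclisation and gives 10, also isolated. Methanolysis (K2CO3, MeOH, 0 °C) then comes back to the route at 11. This fallback makes no compound outside the list (F0).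

Step 3 may open the acetal the wrong way round (arylmethyl on the secondary oxygen), or the Lewis acid and silane may reduce the veratryl benzylic C–O bond of ring A. The fallback sets out from 6 and 5 and replaces acetal opening by direct selective O-alkylation. NaBH4 (THF–H2O, 0 °C) reduces 6 to 4-(hydroxymethyl)-2-methoxyphenyl acetate F1. PBr3 (Et2O, 0 °C) converts it into 4-(bromomethyl)-2-methoxyphenyl acetate F2. Ag2O-mediated mono-alkylation of diol 5 with F2 (CH2Cl2, 23 °C), selective for the primary hydroxyl under neutral conditions that spare the aryl acetate, comes back to the route at 8.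

Step 1 may suffer from retro-aldol loss or a low yield of the dianion aldol. The fallback sets out from 1 and avoids the aldol and the tetraol altogether. The same dianion (LiN(iPr)2, 2.2 equiv, THF, −78 → −40 °C) is alkylated anti to the alkoxide with 3,4-dimethoxybenzyl bromide (BrCc1ccc(OC)c(OC)c1) to give (3R,4R)-3-(3,4-dimethoxybenzyl)-4-hydroxyoxolan-2-one F3. LiAlH4 (THF) reduces it to (2S,3R)-2-(3,4-dimethoxybenzyl)butane-1,3,4-triol F4. DDQ (CH2Cl2, 0 °C) then oxidises the electron-rich benzylic C–H to the cation, which the terminal primary hydroxyl traps trans to CH2OH, coming back to the route at 5.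

**Further compounds**
F0 | step 4 | none | none
F1 | step 3 | 4-(hydroxymethyl)-2-methoxyphenyl acetate | CC(=O)Oc1ccc(CO)cc1OC
F2 | step 3 | 4-(bromomethyl)-2-methoxyphenyl acetate | CC(=O)Oc1ccc(CBr)cc1OC
F3 | step 1 | (3R,4R)-3-(3,4-dimethoxybenzyl)-4-hydroxyoxolan-2-one | O=C1OC[C@H](O)[C@H]1Cc1ccc(OC)c(OC)c1
F4 | step 1 | (2S,3R)-2-(3,4-dimethoxybenzyl)butane-1,3,4-triol | OC[C@H](O)[C@H](CO)Cc1ccc(OC)c(OC)c1
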